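**Strategy.** The route rests on cutting ring C at O1–C8a and C4–C4a, the two bonds by which the chain O1–C2–C3–C4 is anchored to the neighbouring ring A carbons C8a and C4a. One operation then rebuilds both: an aryne spanning C4a≡C8a accepts the alkoxide of an (S)-β-hydroxy Weinreb amide at C8a, and the carbanion left at C4a closes the pyranone on the amide carbonyl. The C2 configuration, set earlier by asymmetric transfer hydrogenation, rides through untouched. The precursors are an ortho-silyl aryl triflate whose C5 chlorine steers the addition and is removed afterwards, and a chromene-substituted hydroxy amide.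

Key step: step 12

Remark: atoms are numbered as in a flavanone; ring A is started from 2-chloro-4-hydroxybenzaldehyde so that its two oxygens are distinguished from the outset (the formyl carbon becomes the triflate-bearing carbon), and commercial 3-chloro-3-methylbut-1-yne serves as the activated propargyl donor.

**Ring A aryne precursor (steps 1–7)**

Step 1
Reactants: 1 2-chloro-4-hydroxybenzaldehyde
Product: 2 2-chloro-4-(methoxymethoxy)benzaldehyde
Conditions: MOMCl, iPr2NEt, CH2Cl2, 0 °C → rt
Reagents that add atoms: chloromethyl methyl ether, COCCl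
Why: O-alkylation of the acidic para-formyl phenol installs the acetal that later directs metalation, survives fluoride and comes off with dilute acid.

Step 2
Reactants: 2 2-chloro-4-(methoxymethoxy)benzaldehyde
Product: 4 2-chloro-4-(methoxymethoxy)phenol, via aryl formate 3 (not isolated)
Conditions: mCPBA, CH2Cl2, rt; aq. NaHCO3 wash; then K2CO3 (cat.), MeOH, rt
Reagents that add atoms: 3-chloroperbenzoic acid, O=C(OO)c1cccc(Cl)c1
Why: Baeyer–Villiger oxidation with migration of the electron-rich aryl group (Dakin-type outcome) followed by methanolysis of the formate turns the formyl carbon into the hydroxyl-bearing carbon next to chlorine.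

Step 3
Reactants: 4 2-chloro-4-(methoxymethoxy)phenol
Product: 5 2-bromo-6-chloro-4-(methoxymethoxy)phenol
Conditions: NBS, iPr2NH (cat.), CH2Cl2, 0 °C
Reagents that add atoms: N-bromosuccinimide, O=C1CCC(=O)N1Br
Why: Amine-catalysed electrophilic bromination of a phenol goes ortho to the free hydroxyl, and with the para position and one ortho position blocked only the carbon that will become C8a is open.

Step 4
Reactants: 5 2-bromo-6-chloro-4-(methoxymethoxy)phenol
Product: 9 tert-butyl[2-chloro-4-(methoxymethoxy)-6-(trimethylsilyl)phenoxy]dimethylsilane, via aryl trimethylsilyl ether 6 (not isolated), via aryllithium 7 (not isolated), via lithium phenoxide 8 (not isolated)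
Conditions: HN(SiMe3)2, THF, 65 °C, then evaporate; n-BuLi, THF, −78 °C; TBSOTf, −78 → 0 °C
Reagents that add atoms: hexamethyldisilazane, C[Si](C)(C)N[Si](C)(C)C; tert-butyldimethylsilyl trifluoromethanesulfonate, CC(C)(C)[Si](C)(C)OS(=O)(=O)C(F)(F)F
Why: O-silylation, bromine–lithium exchange and anionic 1,3 O-to-C silyl migration (retro-Brook rearrangement) put the trimethylsilyl group on carbon, and the hindered phenoxide set free is capped in the same flask as a silyl ether that tolerates alkyllithiums.

Step 5
Reactants: 9 tert-butyl[2-chloro-4-(methoxymethoxy)-6-(trimethylsilyl)phenoxy]dimethylsilane; 10 1-bromo-3-methylbut-2-ene (prenyl bromide)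
Product: 13 tert-butyl[2-chloro-4-(methoxymethoxy)-3-(3-methylbut-2-enyl)-6-(trimethylsilyl)phenoxy]dimethylsilane, via aryllithium 11 (not isolated), via arylcopper 12 (not isolated)
Conditions: s-BuLi, THF, −78 °C; CuBr·SMe2, −78 °C; then 10, −78 → 0 °C
Reagents that add atoms: none
Why: Directed ortho-metalation at the one ring position flanked by two directing groups (chlorine and the acetal oxygen; the other free position is shielded by silicon), then transmetalation to copper and SN2 coupling at the primary carbon of the allylic bromide.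

Step 6
Reactants: 13 tert-butyl[2-chloro-4-(methoxymethoxy)-3-(3-methylbut-2-enyl)-6-(trimethylsilyl)phenoxy]dimethylsilane
Product: 14 2-chloro-4-(methoxymethoxy)-3-(3-methylbut-2-enyl)-6-(trimethylsilyl)phenol
Conditions: Bu4NF, AcOH, THF, 0 °C
Reagents that add atoms: none
Why: Buffered fluoride cleavage of the aryl O–Si bond, in which the aryl C–Si bond (no leaving group beside it yet), the acetal and the alkene should be untouched.

Step 7
Reactants: 14 2-chloro-4-(methoxymethoxy)-3-(3-methylbut-2-enyl)-6-(trimethylsilyl)phenol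
Product: 15 2-chloro-4-(methoxymethoxy)-3-(3-methylbut-2-enyl)-6-(trimethylsilyl)phenyl trifluoromethanesulfonate
Conditions: Tf2O, pyridine, CH2Cl2, −78 → 0 °C
Reagents that add atoms: trifluoromethanesulfonic anhydride, O=S(=O)(OS(=O)(=O)C(F)(F)F)C(F)(F)F
Why: O-sulfonylation of the phenol gives the ortho-silyl aryl triflate, the standard fluoride-triggered aryne precursor, with the triflate on the future C4a and silicon on the future C8a.

**Ring B hydroxy amide (steps 8–11)**

Step 8
Reactants: 16 methyl 4-hydroxybenzoate; 17 3-chloro-3-methylbut-1-yne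
Product: 18 methyl 4-[(2-methylbut-3-yn-2-yl)oxy]benzoate
Conditions: CuCl2·2H2O (cat.), DBU, MeCN, 0 °C → rt
Reagents that add atoms: none
Why: Copper-catalysed propargylic substitution of the tertiary propargyl chloride by the phenoxide, the usual entry to aryl 1,1-dimethylpropargyl ethers.

Step 9
Reactants: 18 methyl 4-[(2-methylbut-3-yn-2-yl)oxy]benzoate
Product: 21 methyl 2,2-dimethyl-2H-chromene-6-carboxylate, via allenyl phenol 19 (not isolated), via quinone methide 20 (not isolated)
Conditions: PhNEt2, 190 °C
Reagents that add atoms: none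
Why: Thermal aromatic propargyl Claisen rearrangement, 1,5-hydrogen shift and oxa-6π-electrocyclisation form the 2,2-dimethylchromene, and since both positions ortho to oxygen are equivalent only one product can form.

Step 10
Reactants: 21 methyl 2,2-dimethyl-2H-chromene-6-carboxylate; 22 N-methoxy-N-methylacetamide
Product: 25 3-(2,2-dimethyl-2H-chromen-6-yl)-N-methoxy-N-methyl-3-oxopropanamide, via amide enolate 23 (not isolated), via ketoamide enolate 24 (not isolated)
Conditions: 22 (2.5 equiv), LiN(iPr)2 (2.5 equiv), THF, −78 °C; then 21, −78 → −20 °C; AcOH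
Reagents that add atoms: none
Why: Crossed Claisen condensation of the amide enolate with a non-enolisable aryl ester, pulled to completion by deprotonation of the β-keto amide, which is why two equivalents of enolate are used.

Step 11
Reactants: 25 3-(2,2-dimethyl-2H-chromen-6-yl)-N-methoxy-N-methyl-3-oxopropanamide
Product: 26 (S)-3-(2,2-dimethyl-2H-chromen-6-yl)-3-hydroxy-N-methoxy-N-methylpropanamide
Conditions: RuCl[(S,S)-TsDPEN](p-cymene) (1 mol%), HCO2H/Et3N (5:2), EtOAc, 40 °C
Reagents that add atoms: none
Why: Asymmetric transfer hydrogenation of an aryl ketone by a bifunctional ruthenium–diamine catalyst, in which the (S,S)-ligand should deliver hydride to the Re face (aryl group held against the η6-arene) and so set the (S)-carbinol centre without touching the chromene alkene.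

**Annulation and end game (steps 12–14)**

Step 12
Reactants: 26 (S)-3-(2,2-dimethyl-2H-chromen-6-yl)-3-hydroxy-N-methoxy-N-methylpropanamide; 15 2-chloro-4-(methoxymethoxy)-3-(3-methylbut-2-enyl)-6-(trimethylsilyl)phenyl trifluoromethanesulfonate
Product: 31 (S)-5-chloro-2-(2,2-dimethyl-2H-chromen-6-yl)-7-(methoxymethoxy)-6-(3-methylbut-2-enyl)chroman-4-one, via potassium alkoxide 27 (not isolated), via aryne 28 (not isolated), via arylpotassium 29 (not isolated), via tetrahedral adduct 30 (not isolated)
Conditions: 26 (1.3 equiv), KH, 18-crown-6, THF, 0 °C; then 15, CsF, THF, 0 °C → rt; AcOH, −20 °C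
Reagents that add atoms: none
Why: Proposed new method: fluoride attack on silicon at C8a with loss of triflate from C4a unveils aryne 28, the preformed alkoxide 27 bonds through oxygen to C8a, and the carbanion 29 thus generated at C4a adds to the amide carbonyl to give adduct 30, which should release the ketone only on acidic quench so that the base-sensitive chromanone never meets free base. The closest known reaction types are the fluoride-promoted annulation of arynes with salicylate esters to xanthones, the O-arylation of alkoxides by arynes and the acylation of aryl anions by N-methoxy-N-methyl amides. Ring C closes by 6-exo-trig attack of C4a on the amide carbonyl. No lasting stereocentre is formed: C2 keeps its (S) configuration because the C2–O bond is never broken, and the hemiaminal centre at C4 disappears on work-up. Regiochemistry is the selectivity at stake, and the C5 chlorine polarises the aryne so that oxygen enters at the remote carbon C8a, since the carbanion then develops at C4a where the adjacent C–Cl dipole stabilises it, while the C7 ether one position further away has only a feeble contrary influence. Acyl capture must also outrun protonation of C4a, which the proton-free medium (alkoxide made with KH, no amine or alcohol present) and the six-membered transition state should favour over the slower carbon-to-carbon proton transfer from C3.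

Step 13
Reactants: 31 (S)-5-chloro-2-(2,2-dimethyl-2H-chromen-6-yl)-7-(methoxymethoxy)-6-(3-methylbut-2-enyl)chroman-4-one
Product: 32 (S)-2-(2,2-dimethyl-2H-chromen-6-yl)-7-(methoxymethoxy)-6-(3-methylbut-2-enyl)chroman-4-one
Conditions: Pd(OAc)2 (5 mol%), XPhos (10 mol%), HCO2Na, DMF, 80 °C
Reagents that add atoms: none
Why: Palladium-catalysed hydrodehalogenation, in which zerovalent palladium inserts into the C5–Cl bond activated by the neighbouring ketone, formate replaces chloride and loses CO2, and C–H reductive elimination follows under a base too weak to open the chromanone.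

Step 14
Reactants: 32 (S)-2-(2,2-dimethyl-2H-chromen-6-yl)-7-(methoxymethoxy)-6-(3-methylbut-2-enyl)chroman-4-one
Product: 33 Dinklagin A, (S)-2-(2,2-dimethyl-2H-chromen-6-yl)-7-hydroxy-6-(3-methylbut-2-enyl)chroman-4-one
Conditions: aq. HCl (1 M), MeOH, 40 °C
Reagents that add atoms: none
Why: Acid-catalysed acetal exchange with methanol frees the C7 phenol under conditions mild enough for the prenyl group, the chromene and the C2 centre.

**Compound list**

1 | 2-chloro-4-hydroxybenzaldehyde | O=Cc1ccc(O)cc1Cl | starting material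
2 | 2-chloro-4-(methoxymethoxy)benzaldehyde | COCOc1ccc(C=O)c(Cl)c1 | intermediate
3 | 2-chloro-4-(methoxymethoxy)phenyl formate | COCOc1ccc(OC=O)c(Cl)c1 | intermediate
4 | 2-chloro-4-(methoxymethoxy)phenol | COCOc1ccc(O)c(Cl)c1 | intermediate
5 | 2-bromo-6-chloro-4-(methoxymethoxy)phenol | COCOc1cc(Cl)c(O)c(Br)c1 | intermediate
6 | [2-bromo-6-chloro-4-(methoxymethoxy)phenoxy]trimethylsilane | COCOc1cc(Cl)c(O[Si](C)(C)C)c(Br)c1 | intermediate
7 | [3-chloro-5-(methoxymethoxy)-2-(trimethylsilyloxy)phenyl]lithium | COCOc1cc(Cl)c(O[Si](C)(C)C)c([Li])c1 | intermediate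
8 | lithium 2-chloro-4-(methoxymethoxy)-6-(trimethylsilyl)phenoxide | [Li+].[O-]c1c(Cl)cc(OCOC)cc1[Si](C)(C)C | intermediate
9 | tert-butyl[2-chloro-4-(methoxymethoxy)-6-(trimethylsilyl)phenoxy]dimethylsilane | COCOc1cc(Cl)c(O[Si](C)(C)C(C)(C)C)c([Si](C)(C)C)c1 | intermediate
10 | 1-bromo-3-methylbut-2-ene (prenyl bromide) | CC(C)=CCBr | starting material
11 | [3-(tert-butyldimethylsilyloxy)-2-chloro-6-(methoxymethoxy)-4-(trimethylsilyl)phenyl]lithium | COCOc1cc([Si](C)(C)C)c(O[Si](C)(C)C(C)(C)C)c(Cl)c1[Li] | intermediate
12 | [3-(tert-butyldimethylsilyloxy)-2-chloro-6-(methoxymethoxy)-4-(trimethylsilyl)phenyl]copper | COCOc1cc([Si](C)(C)C)c(O[Si](C)(C)C(C)(C)C)c(Cl)c1[Cu] | intermediate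
13 | tert-butyl[2-chloro-4-(methoxymethoxy)-3-(3-methylbut-2-enyl)-6-(trimethylsilyl)phenoxy]dimethylsilane | CC(C)=CCc1c(Cl)c(O[Si](C)(C)C(C)(C)C)c([Si](C)(C)C)cc1OCOC | intermediate
14 | 2-chloro-4-(methoxymethoxy)-3-(3-methylbut-2-enyl)-6-(trimethylsilyl)phenol | CC(C)=CCc1c(Cl)c(O)c([Si](C)(C)C)cc1OCOC | intermediate
15 | 2-chloro-4-(methoxymethoxy)-3-(3-methylbut-2-enyl)-6-(trimethylsilyl)phenyl trifluoromethanesulfonate | CC(C)=CCc1c(Cl)c(OS(=O)(=O)C(F)(F)F)c([Si](C)(C)C)cc1OCOC | intermediate
16 | methyl 4-hydroxybenzoate | COC(=O)c1ccc(O)cc1 | starting material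
17 | 3-chloro-3-methylbut-1-yne | CC(C)(Cl)C#C | starting material
18 | methyl 4-[(2-methylbut-3-yn-2-yl)oxy]benzoate | COC(=O)c1ccc(OC(C)(C)C#C)cc1 | intermediate
19 | methyl 4-hydroxy-3-(3-methylbuta-1,2-dienyl)benzoate | COC(=O)c1ccc(O)c(C=C=C(C)C)c1 | intermediate
20 | methyl 3-(3-methylbut-2-enylidene)-4-oxocyclohexa-1,5-diene-1-carboxylate | COC(=O)C1=CC(=CC=C(C)C)C(=O)C=C1 | intermediate
21 | methyl 2,2-dimethyl-2H-chromene-6-carboxylate | COC(=O)c1ccc2c(c1)C=CC(C)(C)O2 | intermediate
22 | N-methoxy-N-methylacetamide | CC(=O)N(C)OC | starting material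
23 | lithium enolate of N-methoxy-N-methylacetamide | [Li+].[O-]C(=C)N(C)OC | intermediate
24 | lithium enolate of 3-(2,2-dimethyl-2H-chromen-6-yl)-N-methoxy-N-methyl-3-oxopropanamide | [Li+].[O-]C(=CC(=O)N(C)OC)c1ccc2c(c1)C=CC(C)(C)O2 | intermediate
25 | 3-(2,2-dimethyl-2H-chromen-6-yl)-N-methoxy-N-methyl-3-oxopropanamide | O=C(CC(=O)N(C)OC)c1ccc2c(c1)C=CC(C)(C)O2 | intermediate
26 | (S)-3-(2,2-dimethyl-2H-chromen-6-yl)-3-hydroxy-N-methoxy-N-methylpropanamide | O[C@H](c1ccc2c(c1)C=CC(C)(C)O2)CC(=O)N(C)OC | intermediate
27 | potassium (S)-1-(2,2-dimethyl-2H-chromen-6-yl)-3-[methoxy(methyl)amino]-3-oxopropan-1-olate | [K+].[O-][C@H](c1ccc2c(c1)C=CC(C)(C)O2)CC(=O)N(C)OC | intermediate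
28 | 3-chloro-5-(methoxymethoxy)-4-(3-methylbut-2-enyl)benzyne (triple bond between the former triflate and silyl carbons) | CC(C)=CCC1=C(Cl)C#CC=C1OCOC | intermediate
29 | [2-chloro-6-{(1S)-1-(2,2-dimethyl-2H-chromen-6-yl)-3-[methoxy(methyl)amino]-3-oxopropoxy}-4-(methoxymethoxy)-3-(3-methylbut-2-enyl)phenyl]potassium | CC(C)=CCc1c(Cl)c([K])c(cc1OCOC)O[C@H](c1ccc2c(c1)C=CC(C)(C)O2)CC(=O)N(C)OC | intermediate
30 | potassium (2S)-5-chloro-2-(2,2-dimethyl-2H-chromen-6-yl)-4-[methoxy(methyl)amino]-7-(methoxymethoxy)-6-(3-methylbut-2-enyl)chroman-4-olate (C4 configuration undefined) | CC(C)=CCc1c(Cl)c2c(cc1OCOC)O[C@H](c1ccc3c(c1)C=CC(C)(C)O3)CC2([O-])N(C)OC.[K+] | intermediate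
31 | (S)-5-chloro-2-(2,2-dimethyl-2H-chromen-6-yl)-7-(methoxymethoxy)-6-(3-methylbut-2-enyl)chroman-4-one | CC(C)=CCc1c(Cl)c2c(cc1OCOC)O[C@H](c1ccc3c(c1)C=CC(C)(C)O3)CC2=O | intermediate
32 | (S)-2-(2,2-dimethyl-2H-chromen-6-yl)-7-(methoxymethoxy)-6-(3-methylbut-2-enyl)chroman-4-one | CC(C)=CCc1cc2c(cc1OCOC)O[C@H](c1ccc3c(c1)C=CC(C)(C)O3)CC2=O | intermediate
33 | Dinklagin A, (S)-2-(2,2-dimethyl-2H-chromen-6-yl)-7-hydroxy-6-(3-methylbut-2-enyl)chroman-4-one | CC(C)=CCc1cc2c(cc1O)O[C@H](c1ccc3c(c1)C=CC(C)(C)O3)CC2=O | target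

**Step count.** Total: 14 steps. Longest linear sequence: 10 steps (steps 1–7, then 12–14); the hydroxy amide arm (steps 8–11) joins at step 12.

**Steps most likely to fail**

1. Step 12. Three processes can undermine it: protonation of the C4a carbanion before it reaches the amide (plain O-arylation), retro-aldol cleavage or β-elimination of the alkoxide before it meets the aryne, and early collapse of the adduct followed by base-induced opening of the chromanone, which would erode the C2 configuration. The fallback uses known chemistry, sets out from 25 and returns at 32, so it also bypasses step 13. Ketone 25 is reduced with the enantiomeric catalyst RuCl[(R,R)-TsDPEN](p-cymene) to (R)-3-(2,2-dimethyl-2H-chromen-6-yl)-3-hydroxy-N-methoxy-N-methylpropanamide F1. In parallel, commercial 4,6-dibromobenzene-1,3-diol is mono-protected (MOMCl, iPr2NEt) to 2,4-dibromo-5-(methoxymethoxy)phenol F2 and silylated (iPr3SiCl, imidazole) to [2,4-dibromo-5-(methoxymethoxy)phenoxy]triisopropylsilane F3. The bromine beside the chelating acetal is exchanged (n-BuLi, −78 °C) and coupled with 10 through copper (CuBr·SMe2) to [2-bromo-5-(methoxymethoxy)-4-(3-methylbut-2-enyl)phenoxy]triisopropylsilane F4, and the silyl ether is cleaved (Bu4NF) to 2-bromo-5-(methoxymethoxy)-4-(3-methylbut-2-enyl)phenol F5. Mitsunobu etherification of F5 with F1 (PPh3, DIAD, toluene, 0 °C) inverts the carbinol carbon and should give (S)-3-[2-bromo-5-(methoxymethoxy)-4-(3-methylbut-2-enyl)phenoxy]-3-(2,2-dimethyl-2H-chromen-6-yl)-N-methoxy-N-methylpropanamide F6. Bromine–lithium exchange (t-BuLi, THF, −100 °C) and Parham-type cyclisation of the aryllithium onto the Weinreb amide then close ring C and deliver 32.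

2. Step 13. Oxidative addition at the doubly ortho-substituted C5–Cl bond may be slow, palladium hydride may shift or saturate the prenyl and chromene double bonds, and long heating with formate may open ring C and scramble C2. The fallback sets out from 31 and returns at 32, replacing the hydride pathway by a boron relay. Miyaura borylation (Pd2(dba)3, XPhos, bis(pinacolato)diboron, KOAc, 1,4-dioxane, 90 °C) should give (S)-2-(2,2-dimethyl-2H-chromen-6-yl)-7-(methoxymethoxy)-6-(3-methylbut-2-enyl)-5-(4,4,5,5-tetramethyl-1,3,2-dioxaborolan-2-yl)chroman-4-one F7. Its crowded C–B bond, flanked by the ketone and the prenyl group, is then cleaved by protodeboronation (AgNO3 cat., Et3N, aqueous EtOH, 60 °C), so no palladium hydride is ever present.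

3. Step 5. The ortho-chloro aryllithium may lose LiCl on warming (aryne formation), and the copper coupling may proceed with allylic transposition to the 1,1-dimethylallyl isomer. The fallback sets out from 9 and returns at 13, forming the C–C bond by cross-coupling. Aryllithium 11 is quenched at −78 °C with I2 to tert-butyl[2-chloro-3-iodo-4-(methoxymethoxy)-6-(trimethylsilyl)phenoxy]dimethylsilane F8. Stille coupling of F8 with tributyl(3-methylbut-2-enyl)stannane (Pd(PPh3)4, DMF, 90 °C, no fluoride additive) at the C–I bond should then give 13.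

Further compounds
F1 | step 12 | (R)-3-(2,2-dimethyl-2H-chromen-6-yl)-3-hydroxy-N-methoxy-N-methylpropanamide | O[C@@H](c1ccc2c(c1)C=CC(C)(C)O2)CC(=O)N(C)OC
F2 | step 12 | 2,4-dibromo-5-(methoxymethoxy)phenol | COCOc1cc(O)c(Br)cc1Br
F3 | step 12 | [2,4-dibromo-5-(methoxymethoxy)phenoxy]triisopropylsilane | COCOc1cc(O[Si](C(C)C)(C(C)C)C(C)C)c(Br)cc1Br
F4 | step 12 | [2-bromo-5-(methoxymethoxy)-4-(3-methylbut-2-enyl)phenoxy]triisopropylsilane | CC(C)=CCc1cc(Br)c(O[Si](C(C)C)(C(C)C)C(C)C)cc1OCOC
F5 | step 12 | 2-bromo-5-(methoxymethoxy)-4-(3-methylbut-2-enyl)phenol | CC(C)=CCc1cc(Br)c(O)cc1OCOC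
F6 | step 12 | (S)-3-[2-bromo-5-(methoxymethoxy)-4-(3-methylbut-2-enyl)phenoxy]-3-(2,2-dimethyl-2H-chromen-6-yl)-N-methoxy-N-methylpropanamide | CC(C)=CCc1cc(Br)c(cc1OCOC)O[C@H](c1ccc2c(c1)C=CC(C)(C)O2)CC(=O)N(C)OC
F7 | step 13 | (S)-2-(2,2-dimethyl-2H-chromen-6-yl)-7-(methoxymethoxy)-6-(3-methylbut-2-enyl)-5-(4,4,5,5-tetramethyl-1,3,2-dioxaborolan-2-yl)chroman-4-one | CC(C)=CCc1c(B2OC(C)(C)C(C)(C)O2)c2c(cc1OCOC)O[C@H](c1ccc3c(c1)C=CC(C)(C)O3)CC2=O
F8 | step 5 | tert-butyl[2-chloro-3-iodo-4-(methoxymethoxy)-6-(trimethylsilyl)phenoxy]dimethylsilane | COCOc1cc([Si](C)(C)C)c(O[Si](C)(C)C(C)(C)C)c(Cl)c1I
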